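Ring A is closed last, between the carbinol carbon C3 and the quaternary C4 (labdane numbering), by a copper-catalysed decarboxylative nitrile aldol. The step exploits the 1,3-diol C3(OH)–C4–C19H2OH of ring A: C19 is carried as a slim, axial-seeking nitrile on a cyano acid, so loss of CO2 gives a linear keteniminate that attacks the C3 aldehyde, forming the bond, the C4 quaternary centre and the C3 carbinol in one operation. The precursor is a monocyclic ring B cyclohexane carrying C5, C9, C10 in place, an aldehyde arm on C10 and an α-cyano acid on C5. An auxiliary-controlled syn-aldol then adds the lactone.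

Key step: step 10

Remark: labdane numbering is used throughout (ring A = C1–C5, C10; ring B = C5–C10; C17 = exocyclic CH2; C18 = methyl and C19 = hydroxymethyl on C4; C20 = methyl on C10; C11–C16 = side chain and lactone).
Remark: compounds 3–19 carry the cyano-bearing carbon (the future C4) as both epimers; it becomes trigonal in step 10, so no configuration is written for it.

Step 1
Reactants: 1 ethyl 2-cyanopropanoate; 2 allyl bromide
Product: 3 ethyl 2-cyano-2-methylpent-4-enoate
Conditions: K2CO3, acetone, 56 °C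
Reagents that add atoms: none
Why: C-alkylation of a stabilised cyanoester carbanion with a reactive allylic halide (SN2) builds the future C4 with C18, C19 and the carbon that becomes C5.

Step 2
Reactants: 3 ethyl 2-cyano-2-methylpent-4-enoate
Product: 5 ethyl 2-cyano-2-methyl-4-oxobutanoate, via secondary ozonide 4 (not isolated)
Conditions: O3, CH2Cl2, −78 °C; then PPh3, −78 → 23 °C
Reagents that add atoms: ozone, O=[O+][O-]
Why: ozonolysis with reductive work-up cleaves the only alkene to the aldehyde that becomes C10, ester and nitrile being inert.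

Step 3
Reactants: 5 ethyl 2-cyano-2-methyl-4-oxobutanoate; 6 methyl vinyl ketone
Product: 7 ethyl (3R)-2-cyano-3-formyl-2-methyl-6-oxoheptanoate
Conditions: (R)-2-[diphenyl(trimethylsilyloxy)methyl]pyrrolidine (10 mol %), ethyl 3,4-dihydroxybenzoate (20 mol %), neat, 4 °C
Reagents that add atoms: none
Why: enamine-catalysed asymmetric Michael addition, in which the (E)-enamine of 5 is attacked by the enone on the face away from the diarylsilyloxymethyl group, should set C5 as (R) in 7 whichever epimer of the quaternary carbon reacts.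

Step 4
Reactants: 7 ethyl (3R)-2-cyano-3-formyl-2-methyl-6-oxoheptanoate
Product: 9 ethyl 2-cyano-2-[(1S)-4-oxocyclohex-2-en-1-yl]propanoate, via aldol 8 (not isolated)
Conditions: p-TsOH·H2O (10 mol %), toluene, 80 °C, removal of water
Reagents that add atoms: none
Why: acid-catalysed intramolecular aldol condensation closes ring B because only the methyl-side enol of the ketone reaches the aldehyde through a six-membered ring, and C5, shielded by the quaternary carbon, should be slow to enolise.

Step 5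
Reactants: 9 ethyl 2-cyano-2-[(1S)-4-oxocyclohex-2-en-1-yl]propanoate
Product: 10 ethyl 2-cyano-2-[(1S,2R)-2-methyl-4-(trimethylsilyloxy)cyclohex-3-en-1-yl]propanoate
Conditions: Me2CuLi (from MeLi, CuI), TMSCl, THF, −78 °C; Et3N, pentane work-up
Reagents that add atoms: lithium dimethylcuprate, [Li+].C[Cu-]C; chlorotrimethylsilane, C[Si](C)(C)Cl
Why: cuprate 1,4-addition with silyl trapping brings in C20 anti to the C5 substituent and fixes the enol ether toward C9; the new centre is erased again in step 6.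

Step 6
Reactants: 10 ethyl 2-cyano-2-[(1S,2R)-2-methyl-4-(trimethylsilyloxy)cyclohex-3-en-1-yl]propanoate
Product: 11 ethyl 2-cyano-2-[(1S)-2-methyl-4-oxocyclohex-2-en-1-yl]propanoate
Conditions: Pd(OAc)2 (1.05 equiv), MeCN, 23 °C
Reagents that add atoms: none
Why: Saegusa–Ito oxidation (palladium enolate, then β-hydride elimination from C10) regenerates the enone on the side defined by the silyl enol ether, now with the C20 methyl on the β-carbon.

Step 7
Reactants: 11 ethyl 2-cyano-2-[(1S)-2-methyl-4-oxocyclohex-2-en-1-yl]propanoate; 12 2-(2-bromoethyl)-1,3-dioxolane; 13 tert-butyl bromoacetate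
Product: 16 tert-butyl 2-[(1S,2R,3S)-3-(2-cyano-1-ethoxy-1-oxopropan-2-yl)-2-[2-(1,3-dioxolan-2-yl)ethyl]-2-methyl-6-oxocyclohexyl]acetate, via Grignard reagent 14 (not isolated), via magnesium enolate 15 (not isolated)
Conditions: Mg, THF, 25 °C; then 11, CuBr·SMe2 (20 mol %), THF, −40 °C; then 13, HMPA, −40 → 23 °C; work-up; DBU, CH2Cl2, 23 °C
Reagents that add atoms: none
Why: copper-catalysed Grignard 1,4-addition should deliver the C1–C3 arm anti to the bulky C5 substituent (C10 quaternary, methyl cis to C5–C4), the regiodefined enolate is alkylated at C9 by the α-bromo ester, and DBU equilibrates the ketone α-carbon C9 to the equatorial epimer (side chain cis to the C10 methyl).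

Step 8
Reactants: 16 tert-butyl 2-[(1S,2R,3S)-3-(2-cyano-1-ethoxy-1-oxopropan-2-yl)-2-[2-(1,3-dioxolan-2-yl)ethyl]-2-methyl-6-oxocyclohexyl]acetate
Product: 17 tert-butyl 2-[(1R,2S,3S)-3-(2-cyano-1-ethoxy-1-oxopropan-2-yl)-2-[2-(1,3-dioxolan-2-yl)ethyl]-2-methyl-6-methylidenecyclohexyl]acetate
Conditions: Ph3PCH3Br, KOt-Bu, toluene, 0 → 70 °C
Reagents that add atoms: methyltriphenylphosphonium bromide, C[P+](c1ccccc1)(c1ccccc1)c1ccccc1.[Br-]
Why: Wittig methylenation turns the C8 ketone into the exocyclic C8=C17 alkene, the ylide being too weak a nucleophile for the hindered esters and the nitrile, and any C9 epimerisation under the basic conditions runs toward the equatorial isomer already present.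

Step 9
Reactants: 17 tert-butyl 2-[(1R,2S,3S)-3-(2-cyano-1-ethoxy-1-oxopropan-2-yl)-2-[2-(1,3-dioxolan-2-yl)ethyl]-2-methyl-6-methylidenecyclohexyl]acetate
Product: 19 2-[(1S,2S,3R)-3-(2-tert-butoxy-2-oxoethyl)-2-methyl-4-methylidene-2-(3-oxopropyl)cyclohexyl]-2-cyanopropanoic acid, via acid acetal 18 (not isolated)
Conditions: LiOH·H2O, THF–H2O, 0 → 23 °C; then 1 M HCl (pH 1), 23 °C
Reagents that add atoms: lithium hydroxide, [Li+].[OH-]; water, O
Why: saponification takes the cyano-activated ethyl ester and leaves the tert-butyl ester, and the dilute acid used for acidification hydrolyses the dioxolane to the C3 aldehyde without touching the alkene.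

Step 10
Reactants: 19 2-[(1S,2S,3R)-3-(2-tert-butoxy-2-oxoethyl)-2-methyl-4-methylidene-2-(3-oxopropyl)cyclohexyl]-2-cyanopropanoic acid
Product: 21 tert-butyl 2-[(1R,4aS,5R,6R,8aS)-5-cyano-6-hydroxy-5,8a-dimethyl-2-methylidenedecahydronaphthalen-1-yl]acetate, via copper keteniminate 20 (not isolated)
Conditions: CuOAc (10 mol %), rac-BINAP (12 mol %), THF, 23 → 40 °C
Reagents that add atoms: none
Why: CuOAc exchanges with the acid to a copper carboxylate that loses CO2 to give a copper keteniminate (C4=C=N–Cu), which adds to the tethered C3 aldehyde and is turned over when the copper alkoxide is protonated by the next molecule of acid. The closest known reaction type is the copper-catalysed decarboxylative aldol or Mannich addition of α,α-disubstituted cyanoacetic acids, used here intramolecularly. Ring A closes in a 6-(enolexo)-exo-trig mode through a chair in which the C5–C4 and C10–C1 bonds are both equatorial on ring B, so the decalin is trans-fused. C4 is controlled by the shape of the nucleophile: the rod-like C=C=N unit takes the axial site syn to the C10 methyl while the C18 methyl stays equatorial (an ester enolate, with a substituent cis to C5, would do the opposite), and both epimers of 19 converge on the same keteniminate. C3 is expected equatorial, the oxygen turned outward and away from the axial hydrogens on C1 and C5, but this is the least certain point of the step. The step needs the carbanion to reach the aldehyde carbon before it is protonated and must spare the tert-butyl ester and the 1,1-disubstituted alkene; the six-membered reach of the aldehyde and the neutral conditions (no enolisation at C2 or C11) should secure this.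

Step 11
Reactants: 21 tert-butyl 2-[(1R,4aS,5R,6R,8aS)-5-cyano-6-hydroxy-5,8a-dimethyl-2-methylidenedecahydronaphthalen-1-yl]acetate
Product: 23 (1R,2R,4aS,5R,8aS)-5-(2-hydroxyethyl)-1-(hydroxymethyl)-1,4a-dimethyl-6-methylidenedecahydronaphthalen-2-ol, via hydroxy aldehyde 22 (not isolated)
Conditions: i-Bu2AlH (6 equiv), toluene, −78 → 23 °C; 1 M HCl, 0 °C; then NaBH4, MeOH, 0 °C
Reagents that add atoms: water, O
Why: hydride reduction takes the tert-butyl ester to the C12 alcohol and the axial nitrile to an aluminium aldimine, which is hydrolysed to the C19 aldehyde and reduced at once by NaBH4 (nitrile-to-aldehyde reduction followed by borohydride reduction), no stereocentre being touched.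

Step 12
Reactants: 23 (1R,2R,4aS,5R,8aS)-5-(2-hydroxyethyl)-1-(hydroxymethyl)-1,4a-dimethyl-6-methylidenedecahydronaphthalen-2-ol
Product: 24 3,19-O-isopropylidene acetal of 23 (six-membered acetonide across O3 and O19, free C12 alcohol)
Conditions: 2,2-dimethoxypropane, PPTS (5 mol %), CH2Cl2, 23 °C
Reagents that add atoms: 2,2-dimethoxypropane, COC(C)(C)OC
Why: acid-catalysed transketalisation should select the cis 1,3-diol (equatorial C3–OH, axial C19–OH) as its six-membered acetonide and leave the primary C12 alcohol free.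

Step 13
Reactants: 24 3,19-O-isopropylidene acetal of 23
Product: 25 C12 aldehyde of the 3,19-acetonide (2-substituted acetaldehyde on C9)
Conditions: Dess–Martin periodinane, NaHCO3, CH2Cl2, 0 → 23 °C
Reagents that add atoms: none
Why: buffered Dess–Martin oxidation converts the only free alcohol to the aldehyde without acid that could cleave the acetonide or move the exocyclic alkene.

Step 14
Reactants: 26 methyl 2-[(4S)-2,2-dimethyl-1,3-dioxolan-4-yl]acetate
Product: 27 2-[(4S)-2,2-dimethyl-1,3-dioxolan-4-yl]acetic acid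
Conditions: LiOH·H2O, THF–H2O, 0 °C; then 1 M HCl to pH 4, 0 °C
Reagents that add atoms: lithium hydroxide, [Li+].[OH-]
Why: mild ester saponification with a cold acidification to pH 4 gives the acid with the acetonide and the C14 centre intact.

Step 15
Reactants: 27 2-[(4S)-2,2-dimethyl-1,3-dioxolan-4-yl]acetic acid; 28 (4R)-4-benzyl-1,3-oxazolidin-2-one
Product: 30 (4R)-4-benzyl-3-{2-[(4S)-2,2-dimethyl-1,3-dioxolan-4-yl]acetyl}-1,3-oxazolidin-2-one, via mixed pivalic anhydride 29 (not isolated)
Conditions: t-BuCOCl, Et3N, THF, −20 °C; then 28, LiCl, −20 → 23 °C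
Reagents that add atoms: none
Why: N-acylation of the oxazolidinone through the mixed anhydride under LiCl activation attaches the auxiliary without strong base, so the β-alkoxy acyl unit cannot eliminate.

Step 16
Reactants: 30 (4R)-4-benzyl-3-{2-[(4S)-2,2-dimethyl-1,3-dioxolan-4-yl]acetyl}-1,3-oxazolidin-2-one; 25 C12 aldehyde of the 3,19-acetonide
Product: 32 (4R)-4-benzyl-3-[(2S,3S)-2-[(4S)-2,2-dimethyl-1,3-dioxolan-4-yl]-3-hydroxy-4-(C9 of the decalin acetonide)butanoyl]-1,3-oxazolidin-2-one, via boron enolate 31 (not isolated)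
Conditions: n-Bu2BOTf, i-Pr2NEt, CH2Cl2, −78 → 0 °C; then 25, −78 → 0 °C; pH 7 buffer, MeOH, 30% H2O2, 0 °C
Reagents that add atoms: none
Why: Evans syn-aldol reaction, in which the (Z)-boron enolate reacts through a Zimmerman–Traxler chair on the face dictated by the (R)-benzyl auxiliary, should set C13 (S) and C12 (S) together, the C14 centre being a bystander.

Step 17
Reactants: 32 (4R)-4-benzyl-3-[(2S,3S)-2-[(4S)-2,2-dimethyl-1,3-dioxolan-4-yl]-3-hydroxy-4-(C9 of the decalin acetonide)butanoyl]-1,3-oxazolidin-2-one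
Product: 34 CNP0113086.2, via deprotected hydroxy imide 33 (not isolated)
Conditions: AcOH–H2O (4:1), 40 °C
Reagents that add atoms: none
Why: mild acid hydrolysis removes both acetonides and the freed primary C15 alcohol acylates itself on the imide carbonyl (5-exo-trig lactonisation), releasing the auxiliary under conditions too mild to dehydrate the β-hydroxy lactone or to move the C8=C17 alkene.

Compound list
1 | ethyl 2-cyanopropanoate (racemic) | CCOC(=O)C(C)C#N | starting material
2 | allyl bromide | C=CCBr | starting material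
3 | ethyl 2-cyano-2-methylpent-4-enoate (racemic) | CCOC(=O)C(C)(C#N)CC=C | intermediate
4 | secondary ozonide of 3, ethyl 2-cyano-2-methyl-3-(1,2,4-trioxolan-3-yl)propanoate | CCOC(=O)C(C)(C#N)CC1OCOO1 | intermediate
5 | ethyl 2-cyano-2-methyl-4-oxobutanoate (racemic) | CCOC(=O)C(C)(C#N)CC=O | intermediate
6 | methyl vinyl ketone (but-3-en-2-one) | CC(=O)C=C | starting material
7 | ethyl (3R)-2-cyano-3-formyl-2-methyl-6-oxoheptanoate (both C2 epimers) | CC(=O)CC[C@H](C(C)(C#N)C(=O)OCC)C=O | intermediate
8 | ethyl 2-cyano-2-[(1R)-2-hydroxy-4-oxocyclohexyl]propanoate (aldol, carbinol epimers) | O=C1CC[C@H](C(C)(C#N)C(=O)OCC)C(O)C1 | intermediate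
9 | ethyl 2-cyano-2-[(1S)-4-oxocyclohex-2-en-1-yl]propanoate | O=C1CC[C@H](C(C)(C#N)C(=O)OCC)C=C1 | intermediate
10 | ethyl 2-cyano-2-[(1S,2R)-2-methyl-4-(trimethylsilyloxy)cyclohex-3-en-1-yl]propanoate | C[Si](C)(C)OC1=C[C@H](C)[C@@H](C(C)(C#N)C(=O)OCC)CC1 | intermediate
11 | ethyl 2-cyano-2-[(1S)-2-methyl-4-oxocyclohex-2-en-1-yl]propanoate | O=C1CC[C@H](C(C)(C#N)C(=O)OCC)C(C)=C1 | intermediate
12 | 2-(2-bromoethyl)-1,3-dioxolane | BrCCC1OCCO1 | starting material
13 | tert-butyl bromoacetate | BrCC(=O)OC(C)(C)C | starting material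
14 | [2-(1,3-dioxolan-2-yl)ethyl]magnesium bromide | Br[Mg]CCC1OCCO1 | intermediate
15 | bromomagnesium enolate of the 1,4-adduct (C8–O–Mg, C8=C9; C5 and C10 as in 16) | Br[Mg]OC1=C[C@](C)(CCC2OCCO2)[C@@H](C(C)(C#N)C(=O)OCC)CC1 | intermediate
16 | tert-butyl 2-[(1S,2R,3S)-3-(2-cyano-1-ethoxy-1-oxopropan-2-yl)-2-[2-(1,3-dioxolan-2-yl)ethyl]-2-methyl-6-oxocyclohexyl]acetate | O=C1CC[C@H](C(C)(C#N)C(=O)OCC)[C@@](C)(CCC2OCCO2)[C@@H]1CC(=O)OC(C)(C)C | intermediate
17 | tert-butyl 2-[(1R,2S,3S)-3-(2-cyano-1-ethoxy-1-oxopropan-2-yl)-2-[2-(1,3-dioxolan-2-yl)ethyl]-2-methyl-6-methylidenecyclohexyl]acetate | C=C1CC[C@H](C(C)(C#N)C(=O)OCC)[C@@](C)(CCC2OCCO2)[C@@H]1CC(=O)OC(C)(C)C | intermediate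
18 | 2-[(1S,2S,3R)-3-(2-tert-butoxy-2-oxoethyl)-2-[2-(1,3-dioxolan-2-yl)ethyl]-2-methyl-4-methylidenecyclohexyl]-2-cyanopropanoic acid | C=C1CC[C@H](C(C)(C#N)C(=O)O)[C@@](C)(CCC2OCCO2)[C@@H]1CC(=O)OC(C)(C)C | intermediate
19 | 2-[(1S,2S,3R)-3-(2-tert-butoxy-2-oxoethyl)-2-methyl-4-methylidene-2-(3-oxopropyl)cyclohexyl]-2-cyanopropanoic acid | C=C1CC[C@H](C(C)(C#N)C(=O)O)[C@@](C)(CCC=O)[C@@H]1CC(=O)OC(C)(C)C | intermediate
20 | copper keteniminate from 19 (C4=C=N–Cu; ring B centres as in 19; phosphine on copper omitted) | C=C1CC[C@H](C(C)=C=N[Cu])[C@@](C)(CCC=O)[C@@H]1CC(=O)OC(C)(C)C | intermediate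
21 | tert-butyl 2-[(1R,4aS,5R,6R,8aS)-5-cyano-6-hydroxy-5,8a-dimethyl-2-methylidenedecahydronaphthalen-1-yl]acetate | C=C1CC[C@@H]2[C@](C)(C#N)[C@H](O)CC[C@@]2(C)[C@@H]1CC(=O)OC(C)(C)C | intermediate
22 | (1S,2R,4aS,5R,8aS)-2-hydroxy-5-(2-hydroxyethyl)-1,4a-dimethyl-6-methylidenedecahydronaphthalene-1-carbaldehyde | C=C1CC[C@@H]2[C@](C)(C=O)[C@H](O)CC[C@@]2(C)[C@@H]1CCO | intermediate
23 | (1R,2R,4aS,5R,8aS)-5-(2-hydroxyethyl)-1-(hydroxymethyl)-1,4a-dimethyl-6-methylidenedecahydronaphthalen-2-ol | C=C1CC[C@@H]2[C@](C)(CO)[C@H](O)CC[C@@]2(C)[C@@H]1CCO | intermediate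
24 | 3,19-O-isopropylidene acetal of 23 (acetonide across the secondary and the neopentyl primary alcohol; free 2-hydroxyethyl; configuration as in 23) | C=C1CC[C@@H]2[C@]3(C)COC(C)(C)O[C@@H]3CC[C@@]2(C)[C@@H]1CCO | intermediate
25 | C12 aldehyde of 24 (CH2CHO on C9; configuration as in 23) | C=C1CC[C@@H]2[C@]3(C)COC(C)(C)O[C@@H]3CC[C@@]2(C)[C@@H]1CC=O | intermediate
26 | methyl 2-[(4S)-2,2-dimethyl-1,3-dioxolan-4-yl]acetate | COC(=O)C[C@H]1COC(C)(C)O1 | starting material
27 | 2-[(4S)-2,2-dimethyl-1,3-dioxolan-4-yl]acetic acid | OC(=O)C[C@H]1COC(C)(C)O1 | intermediate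
28 | (4R)-4-benzyl-1,3-oxazolidin-2-one | O=C1N[C@H](Cc2ccccc2)CO1 | starting material
29 | mixed anhydride of 27 with pivalic acid | CC(C)(C)C(=O)OC(=O)C[C@H]1COC(C)(C)O1 | intermediate
30 | (4R)-4-benzyl-3-{2-[(4S)-2,2-dimethyl-1,3-dioxolan-4-yl]acetyl}-1,3-oxazolidin-2-one | O=C(C[C@H]1COC(C)(C)O1)N1C(=O)OC[C@H]1Cc1ccccc1 | intermediate
31 | (Z)-dibutylboron enolate of 30 | CCCCB(CCCC)O/C(=C\[C@H]1COC(C)(C)O1)N1C(=O)OC[C@H]1Cc1ccccc1 | intermediate
32 | (4R)-4-benzyl-3-[(2S,3S)-2-[(4S)-2,2-dimethyl-1,3-dioxolan-4-yl]-3-hydroxy-4-(C9 of the decalin 3,19-acetonide)butanoyl]-1,3-oxazolidin-2-one (decalin as in 24) | C=C1CC[C@@H]2[C@]3(C)COC(C)(C)O[C@@H]3CC[C@@]2(C)[C@@H]1C[C@H](O)[C@H](C(=O)N1C(=O)OC[C@H]1Cc1ccccc1)[C@H]1COC(C)(C)O1 | intermediate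
33 | fully deprotected hydroxy imide (free 3-, 19-, 12-, 14- and 15-OH; (12S,13S,14S); auxiliary still on C16) | C=C1CC[C@@H]2[C@](C)(CO)[C@H](O)CC[C@@]2(C)[C@@H]1C[C@H](O)[C@H](C(=O)N1C(=O)OC[C@H]1Cc1ccccc1)[C@H](O)CO | intermediate
34 | CNP0113086.2, (3S,4S)-4-hydroxy-3-{(1S)-1-hydroxy-2-[(1R,4aS,5R,6R,8aS)-6-hydroxy-5-(hydroxymethyl)-5,8a-dimethyl-2-methylidenedecahydronaphthalen-1-yl]ethyl}oxolan-2-one | C=C1CC[C@@H]2[C@](C)(CO)[C@H](O)CC[C@@]2(C)[C@@H]1C[C@H](O)[C@@H]1C(=O)OC[C@H]1O | target

Total step count: 17. Longest linear sequence: 15 steps (steps 1–13, 16, 17); steps 14 and 15 make the lactone fragment.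

Steps most likely to fail

Step 10. The ring may close through the open transition state with the aldehyde oxygen axial, anti to the nitrile, because no metal bridges the two oxygens; the process at risk is facial selection at the carbinol carbon C3, not the C3–C4 bond formation itself. The fallback sets out from 19: the same closure is run and the C3-epimeric alcohol F1 (alone or mixed with 21) is oxidised with Dess–Martin periodinane (NaHCO3, CH2Cl2) to the 3-oxo nitrile F2. C3 is then set by NaBH4 in MeOH at −20 °C, where axial hydride attack on a cyclohexanone flanked by a quaternary carbon should give the equatorial alcohol. The route is rejoined at 21.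

Step 7. The copper-catalysed 1,4-addition may stall at the congested β-carbon next to the fully substituted C5 arm, and kinetic alkylation of the enolate from the face away from the axial C10 methyl may leave C9 as an epimer mixture that equilibrates only partly. The fallback sets out from 11: the addition of 14 is run with CuBr·SMe2, TMSCl and HMPA in THF at −78 °C and stopped at the silyl enol ether F3. MeLi (THF, 0 °C) frees the lithium enolate, which is added to tert-butyl glyoxylate at −78 °C to give the aldol F4; Martin sulfurane dehydrates it to the alkylidene ketone F5. Conjugate reduction with [(Ph3P)CuH]6 in toluene followed by kinetic protonation (2,6-di-tert-butylphenol, −78 °C) from the face opposite the axial C10 methyl sets C9 and returns to 16.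

Step 3. Enamine formation and turnover may be slow for an aldehyde whose α-CH2 sits next to a quaternary carbon, which would cost conversion and let background racemic addition erode the enantioselectivity. The fallback sets out from 5: condensation with (S)-1-amino-2-(methoxymethyl)pyrrolidine gives the SAMP hydrazone F6. Deprotonation (LDA, THF, −78 °C) and alkylation with 2-(2-iodoethyl)-2-methyl-1,3-dioxolane at −100 °C gives the alkylated hydrazone F7, the auxiliary controlling C5. Ozonolysis (CH2Cl2, −78 °C) frees the ketal aldehyde F8, and PPTS in acetone–water removes the ketal to rejoin the route at 7.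

Further compounds
F1 | step 10 | tert-butyl 2-[(1R,4aS,5R,6S,8aS)-5-cyano-6-hydroxy-5,8a-dimethyl-2-methylidenedecahydronaphthalen-1-yl]acetate (C3 epimer of 21) | C=C1CC[C@@H]2[C@](C)(C#N)[C@@H](O)CC[C@@]2(C)[C@@H]1CC(=O)OC(C)(C)C
F2 | step 10 | tert-butyl 2-[(1R,4aS,5R,8aS)-5-cyano-5,8a-dimethyl-2-methylidene-6-oxodecahydronaphthalen-1-yl]acetate | C=C1CC[C@@H]2[C@](C)(C#N)C(=O)CC[C@@]2(C)[C@@H]1CC(=O)OC(C)(C)C
F3 | step 7 | ethyl 2-cyano-2-[(1S,2R)-2-[2-(1,3-dioxolan-2-yl)ethyl]-2-methyl-4-(trimethylsilyloxy)cyclohex-3-en-1-yl]propanoate | C[Si](C)(C)OC1=C[C@](C)(CCC2OCCO2)[C@@H](C(C)(C#N)C(=O)OCC)CC1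
F4 | step 7 | tert-butyl 2-hydroxy-2-[(2R,3S)-3-(2-cyano-1-ethoxy-1-oxopropan-2-yl)-2-[2-(1,3-dioxolan-2-yl)ethyl]-2-methyl-6-oxocyclohexyl]acetate (epimers at the two new centres) | O=C1CC[C@H](C(C)(C#N)C(=O)OCC)[C@@](C)(CCC2OCCO2)C1C(O)C(=O)OC(C)(C)C
F5 | step 7 | tert-butyl 2-[(2R,3S)-3-(2-cyano-1-ethoxy-1-oxopropan-2-yl)-2-[2-(1,3-dioxolan-2-yl)ethyl]-2-methyl-6-oxocyclohexylidene]acetate (either alkene isomer) | O=C1CC[C@H](C(C)(C#N)C(=O)OCC)[C@@](C)(CCC2OCCO2)C1=CC(=O)OC(C)(C)C
F6 | step 3 | ethyl 2-cyano-4-{[(2S)-2-(methoxymethyl)pyrrolidin-1-yl]imino}-2-methylbutanoate (E hydrazone) | CCOC(=O)C(C)(C#N)C/C=N/N1CCC[C@H]1COC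
F7 | step 3 | ethyl (3R)-2-cyano-3-({[(2S)-2-(methoxymethyl)pyrrolidin-1-yl]imino}methyl)-2-methyl-5-(2-methyl-1,3-dioxolan-2-yl)pentanoate | CCOC(=O)C(C)(C#N)[C@@H](CCC1(C)OCCO1)/C=N/N1CCC[C@H]1COC
F8 | step 3 | ethyl (3R)-2-cyano-3-formyl-2-methyl-5-(2-methyl-1,3-dioxolan-2-yl)pentanoate | CCOC(=O)C(C)(C#N)[C@@H](CCC1(C)OCCO1)C=O
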